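Everything rests on cutting the C1''–C2'' bond of the prenyl group on C3 of ring A. C3 is quaternary, carries methyl and prenyl, and lies between C2 and C4, so C2–C3–C4 is a 2,2-dimethylmalonyl unit in which one of two enantiotopic methyl groups has been alkenylated. A single carboxylate-directed, palladium-catalysed C(sp3)–H alkenylation of commercial monomethyl 2,2-dimethylmalonate with 1-iodo-2-methylprop-1-ene forms that bond, sets the only stereocentre and leaves acid and ester arms distinct. The acid arm then acylates the dianion of heptane-2,4-dione, Claisen closure onto the ester gives butanoyl ring A, and the Mannich base of ring B (aspidinol) alkylates C5.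

Key step: step 1

Remarks on the chemistry (assumptions):
- Ring A locants: C1 carries the butanoyl group, C3 is the quaternary carbon, C5 carries the methylene bridge, and C6 is the ring carbonyl between C1 and C5. Ring A compounds are drawn in one enol tautomer, and the CIP descriptors refer to that drawing. The target is (R) at C3.
- The sense of induction of the chiral ligand in step 1 cannot be foretold for this substrate. The ligand antipode that gives (R)-3 is meant; both antipodes are available from L- and D-tert-leucine.

Step 1
Reactants: 1 monomethyl 2,2-dimethylmalonate (3-methoxy-2,2-dimethyl-3-oxopropanoic acid); 2 1-iodo-2-methylprop-1-ene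
Product: 3 (R)-2-(methoxycarbonyl)-2,5-dimethylhex-4-enoic acid
Conditions: Pd(OAc)2 (10 mol%), chiral ligand AcNH–CH(tBu)–CH2–NMe2 (20 mol%), Ag2CO3 (1.0 equiv), Na2CO3 (1.0 equiv), (CF3)2CHOH, 70 °C, sealed tube; 1 in 1.5-fold excess over 2
Reagents that add atoms: none
Why: Proposed new method: the carboxylate of 1 binds divalent palladium carrying the bidentate mono-N-acetyl aminoethyl amine ligand, whose acylamino group acts as internal base in a concerted metalation–deprotonation of one enantiotopic methyl group to give a five-membered palladacycle, after which oxidative addition of 2 gives tetravalent palladium, C(sp3)–C(sp2) reductive elimination forms the C1''–C2'' bond and Ag2CO3 removes iodide to return divalent palladium. The closest known reaction types are the enantioselective carboxylate-directed beta-C–H arylation of gem-dimethyl carboxylic acids with aryl iodides and the amide-directed beta-C–H alkenylation of isobutyric acid derivatives with alkenyl iodides; new here is the union of free-acid direction, an alkenyl iodide and a malonate half-ester. No ring is closed. The new stereocentre (future C3) is decided in the C–H cleavage step by the ligand, whose tert-butyl side chain should force the ester arm and the spectator methyl into different quadrants of the square-planar transition state (reagent control). The step needs discrimination of the two methyl groups, a stop after one alkenylation and freedom from beta-hydride pathways; the quaternary alpha carbon rules out beta-hydride loss and epimerisation and leaves the two methyl groups as the only C–H bonds within reach of a five-membered palladacycle, the new prenyl group crowds the remaining methyl, and 2 is the limiting partner. Acid and ester arms stay distinct for the regiodefined annulation.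

Step 2
Reactants: 3 (R)-2-(methoxycarbonyl)-2,5-dimethylhex-4-enoic acid; 4 heptane-2,4-dione
Product: 7 methyl (R)-2-methyl-2-(3-methylbut-2-en-1-yl)-3,5,7-trioxodecanoate, via acid chloride 5 (not isolated), via dilithium dienolate 6 (not isolated)
Conditions: a) 3, 1-chloro-N,N,2-trimethylprop-1-en-1-amine (1.1 equiv), CH2Cl2, 0 °C to rt; b) 4 (2.5 equiv), LiN(iPr)2 (5.0 equiv), THF, −78 to 0 °C, then solution of 5 at −78 °C, warm to −20 °C; cold aq NH4Cl
Reagents that add atoms: none
Why: Chlorination with the alpha-chloroenamine is neutral, so no HCl can add to the prenyl alkene, and in this terminal acylation of a beta-diketone dianion the last-formed methyl-side carbanion of 6 attacks the acid chloride far faster than the methyl ester while excess 6 takes up the acidic proton of the product; the quaternary stereocentre has no alpha hydrogen and is untouched.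

Step 3
Reactants: 7 methyl (R)-2-methyl-2-(3-methylbut-2-en-1-yl)-3,5,7-trioxodecanoate
Product: 8 (R)-2-butanoyl-3,5-dihydroxy-4-methyl-4-(3-methylbut-2-en-1-yl)cyclohexa-2,5-dien-1-one
Conditions: NaOMe (3 equiv), MeOH, 65 °C; then cold 1 M HCl
Reagents that add atoms: none
Why: Intramolecular Claisen (Dieckmann-type) condensation in which the doubly activated C6 carbon of the chain attacks the methyl ester in a 6-exo-trig closure; no aldol alternative exists because the carbon next to the ester is quaternary, any O-acylated lactone reopens under methoxide, and the stabilised triketonate of 8 is the thermodynamic sink, the stereocentre taking no part.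

Step 4
Reactants: 9 2,4,6-trihydroxytoluene (2-methylbenzene-1,3,5-triol); 10 butanoyl chloride
Product: 11 1-(2,4,6-trihydroxy-3-methylphenyl)butan-1-one
Conditions: AlCl3 (3.5 equiv), PhNO2–CH2Cl2, 0 to 40 °C; then ice–HCl
Reagents that add atoms: none
Why: Friedel–Crafts acylation of a phloroglucinol whose two free ring positions are equivalent, so a single regioisomer should form, and the first acyl group deactivates the ring against a second.

Step 5
Reactants: 11 1-(2,4,6-trihydroxy-3-methylphenyl)butan-1-one
Product: 12 1-(2,6-dihydroxy-4-methoxy-3-methylphenyl)butan-1-one (aspidinol)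
Conditions: Me2SO4 (1.0 equiv), K2CO3 (1.0 equiv), acetone, rt
Reagents that add atoms: dimethyl sulfate, COS(=O)(=O)OC
Why: Williamson-type O-methylation under weak base should take the hydroxyl para to the ketone, which is the most acidic and cannot be held in the hydrogen-bonded chelate that protects the two ortho hydroxyls, so one equivalent of base and electrophile should stop at this mono-ether.

Step 6
Reactants: 12 1-(2,6-dihydroxy-4-methoxy-3-methylphenyl)butan-1-one
Product: 13 1-{3-[(dimethylamino)methyl]-2,6-dihydroxy-4-methoxy-5-methylphenyl}butan-1-one
Conditions: 37% aq CH2O (1.1 equiv), 40% aq Me2NH (1.2 equiv), EtOH, 0 °C to rt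
Reagents that add atoms: formaldehyde, C=O; dimethylamine, CNC
Why: Mannich reaction in which the iminium ion is attacked by the only unsubstituted ring carbon of 12, activated by its flanking OH and OMe groups.

Step 7
Reactants: 8 (R)-2-butanoyl-3,5-dihydroxy-4-methyl-4-(3-methylbut-2-en-1-yl)cyclohexa-2,5-dien-1-one; 13 1-{3-[(dimethylamino)methyl]-2,6-dihydroxy-4-methoxy-5-methylphenyl}butan-1-one
Product: 15 (R)-2-butanoyl-6-[(3-butanoyl-2,4-dihydroxy-6-methoxy-5-methylphenyl)methyl]-3,5-dihydroxy-4-methyl-4-(3-methylbut-2-en-1-yl)cyclohexa-2,5-dien-1-one, via o-quinone methide 14 (not isolated)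
Conditions: toluene, 100 °C, N2; then wash with cold 0.5 M HCl
Reagents that add atoms: none
Why: On heating, 13 loses Me2NH to give o-quinone methide 14, which the vinylogous acid 8 traps by Michael addition through C5, its only nucleophilic carbon, with rearomatisation of ring B; 13 has no free ring position and so cannot self-condense, and the quaternary stereocentre of ring A is not touched.

Compound list
1 | monomethyl 2,2-dimethylmalonate (3-methoxy-2,2-dimethyl-3-oxopropanoic acid) | COC(=O)C(C)(C)C(=O)O | starting material
2 | 1-iodo-2-methylprop-1-ene | CC(C)=CI | starting material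
3 | (R)-2-(methoxycarbonyl)-2,5-dimethylhex-4-enoic acid | COC(=O)[C@](C)(CC=C(C)C)C(=O)O | intermediate
4 | heptane-2,4-dione | CCCC(=O)CC(C)=O | starting material
5 | methyl (S)-2-(chlorocarbonyl)-2,5-dimethylhex-4-enoate | COC(=O)[C@](C)(CC=C(C)C)C(Cl)=O | intermediate
6 | dilithium hepta-1,3-diene-2,4-bis(olate) (1,3-dianion of 4) | [Li+].[Li+].CCCC([O-])=CC([O-])=C | intermediate
7 | methyl (R)-2-methyl-2-(3-methylbut-2-en-1-yl)-3,5,7-trioxodecanoate | COC(=O)[C@](C)(CC=C(C)C)C(=O)CC(=O)CC(=O)CCC | intermediate
8 | (R)-2-butanoyl-3,5-dihydroxy-4-methyl-4-(3-methylbut-2-en-1-yl)cyclohexa-2,5-dien-1-one | CCCC(=O)C1=C(O)[C@](C)(CC=C(C)C)C(O)=CC1=O | intermediate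
9 | 2,4,6-trihydroxytoluene (2-methylbenzene-1,3,5-triol) | Cc1c(O)cc(O)cc1O | starting material
10 | butanoyl chloride | CCCC(Cl)=O | starting material
11 | 1-(2,4,6-trihydroxy-3-methylphenyl)butan-1-one | CCCC(=O)c1c(O)cc(O)c(C)c1O | intermediate
12 | 1-(2,6-dihydroxy-4-methoxy-3-methylphenyl)butan-1-one (aspidinol) | CCCC(=O)c1c(O)cc(OC)c(C)c1O | intermediate
13 | 1-{3-[(dimethylamino)methyl]-2,6-dihydroxy-4-methoxy-5-methylphenyl}butan-1-one | CCCC(=O)c1c(O)c(CN(C)C)c(OC)c(C)c1O | intermediate
14 | 2-butanoyl-3-hydroxy-5-methoxy-4-methyl-6-methylidenecyclohexa-2,4-dien-1-one | CCCC(=O)C1=C(O)C(C)=C(OC)C(=C)C1=O | intermediate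
15 | (R)-2-butanoyl-6-[(3-butanoyl-2,4-dihydroxy-6-methoxy-5-methylphenyl)methyl]-3,5-dihydroxy-4-methyl-4-(3-methylbut-2-en-1-yl)cyclohexa-2,5-dien-1-one (CNP0219644.1) | CCCC(=O)C1=C(O)[C@](C)(CC=C(C)C)C(O)=C(Cc2c(O)c(C(=O)CCC)c(O)c(C)c2OC)C1=O | target

Total step count: 7. Longest linear sequence: 4 steps (steps 1, 2, 3 and 7; the ring B branch, steps 4, 5, 6 and 7, is equally long).

Steps most likely to fail

Step 1. The catalyst may not turn over, because the electron-poor malonate carboxylate binds divalent palladium weakly or the alkenyl iodide adds slowly. The ligand may discriminate the two methyl groups poorly, a second alkenylation may follow, or the product acid may lactonise onto its new alkene under silver in the fluorinated alcohol. The fallback uses known chemistry, starts outside the route (it replaces 1 and 2, so no numbered compound is its origin) and rejoins at 3. Dimethyl 2-methylpropanedioate (COC(=O)C(C)C(=O)OC) is alkylated with 1-bromo-3-methylbut-2-ene (CC(C)=CCBr) and NaH in THF to give dimethyl 2-methyl-2-(3-methylbut-2-en-1-yl)propanedioate F1. One equivalent of KOH in MeOH–H2O at room temperature cleaves a single ester, the carboxylate formed shielding the second, to give the racemic half-ester rac-2-(methoxycarbonyl)-2,5-dimethylhex-4-enoic acid F2. Classical resolution by fractional crystallisation of a 1-phenylethylammonium salt follows, listed as 1-phenylethylammonium (R)-2-(methoxycarbonyl)-2,5-dimethylhex-4-enoate F3; the amine antipode is to be chosen so that the salt of the (R)-acid is the less soluble one. Acidification with cold dilute HCl then gives 3.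

Step 2. The second deprotonation of the unsymmetrical diketone may not stay on the methyl side, so that the acyl group enters at the propyl-side methylene, or oxygen may be acylated instead of carbon. The fallback sets out from 5 and rejoins at 7. The symmetrical dilithium dienolate of pentane-2,4-dione F4, made from pentane-2,4-dione (CC(=O)CC(C)=O) and LiN(iPr)2 in THF, is acylated by 5 at −78 °C to give methyl (R)-2-methyl-2-(3-methylbut-2-en-1-yl)-3,5,7-trioxooctanoate F5, for which no choice of terminus arises. A further 3 equivalents of LiN(iPr)2 at −78 °C give the trilithium trienolate of the triketo ester F6. Its last-formed terminal carbanion is ethylated by iodoethane (CCI), a terminal alkylation of a polyketone polyanion, to give 7.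

Step 5. Methylation may go on to a second oxygen, or site selection among the three hydroxyls may be lost. The fallback sets out from 10, uses purchased 1,3,5-trimethoxy-2-methylbenzene (Cc1c(OC)cc(OC)cc1OC) in place of 9, and rejoins at 12. Friedel–Crafts acylation with AlCl3 in CH2Cl2 at 0 °C gives 1-(2,4,6-trimethoxy-3-methylphenyl)butan-1-one F7. Excess AlCl3 in chlorobenzene at 80 °C should then cleave only the two ethers that flank the ketone, because the Lewis acid is anchored on the carbonyl oxygen, while the para ether stays, giving 12.

Further compounds
F1 | step 1 | dimethyl 2-methyl-2-(3-methylbut-2-en-1-yl)propanedioate | COC(=O)C(C)(CC=C(C)C)C(=O)OC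
F2 | step 1 | rac-2-(methoxycarbonyl)-2,5-dimethylhex-4-enoic acid | COC(=O)C(C)(CC=C(C)C)C(=O)O
F3 | step 1 | 1-phenylethylammonium (R)-2-(methoxycarbonyl)-2,5-dimethylhex-4-enoate (hand of the amine not drawn) | COC(=O)[C@](C)(CC=C(C)C)C(=O)[O-].CC([NH3+])c1ccccc1
F4 | step 2 | dilithium penta-1,3-diene-2,4-bis(olate) (1,3-dianion of pentane-2,4-dione) | [Li+].[Li+].CC([O-])=CC([O-])=C
F5 | step 2 | methyl (R)-2-methyl-2-(3-methylbut-2-en-1-yl)-3,5,7-trioxooctanoate | COC(=O)[C@](C)(CC=C(C)C)C(=O)CC(=O)CC(C)=O
F6 | step 2 | trilithium trienolate of methyl (R)-2-methyl-2-(3-methylbut-2-en-1-yl)-3,5,7-trioxooctanoate | COC(=O)[C@](C)(CC=C(C)C)C([O-])=CC([O-])=CC([O-])=C.[Li+].[Li+].[Li+]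
F7 | step 5 | 1-(2,4,6-trimethoxy-3-methylphenyl)butan-1-one | CCCC(=O)c1c(OC)cc(OC)c(C)c1OC
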